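A direct plan would dimerise vanillin A1 oxidatively with FeSO4/Na2S2O8 in water to dehydrodivanillin A2, extend both formyl groups of A2 with malonic acid A3 in a double Knoevenagel–Doebner condensation to (E,E)-5,5'-dehydrodiferulic acid A4, and hydrogenate both alkenes of A4 to the target.
Its weakest points would be:
- The radical phenol dimerisation of A1 that forms the biaryl bond: A2 is more easily oxidised than A1, so the step would be held at the dimer only by precipitation, and over-oxidised or oligomeric material would be trapped in a solid that can be purified only by reprecipitation.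
- The double condensation of the barely soluble dialdehyde A2 with malonic acid A3: both formyl groups, each deactivated by a para-phenoxide, would have to react completely to reach A4, with further decarboxylation to vinylphenols as a competing path.
- The closing hydrogenation of A4: it would build nothing and would only erase two alkenes that the condensation with A3 had introduced at the wrong oxidation level.

**Retrosynthetic overview** (biphenyl locants: C1/C1' biaryl carbons, C2/C2' hydroxyl, C3/C3' methoxy, C5/C5' side chain)
- Key disconnection: the two aryl–CH2 bonds at C5 and C5' are cut at once, leading back to two molecules of methyl acrylate and 3,3'-dimethoxybiphenyl-2,2'-diol.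
- In each ring the phenoxide carbon C2 is flanked by C1 (second ring) and C3 (OMe), so C5, para to the oxygen, is the only carbon at which C-alkylation can end in an arene; it is the carbon that carries the chain in the target.
- The biaryl core is assembled first and without oxidant, by borylation–Suzuki homocoupling of 2-bromo-6-methoxyphenol at the carbon the bromine marks; no ring is formed de novo, and both chains are added last, in two directions at once.
- The chains arrive at their final oxidation level, so no aldehyde, alkene, hydrogenation, radical phenol oxidation or double condensation on an insoluble dialdehyde is needed.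

Key step: step 2

Step 1
Reactants: 1 2-bromo-6-methoxyphenol (two molecules)
Product: 3 3,3'-dimethoxybiphenyl-2,2'-diol, via 2-hydroxy-3-methoxyphenylboronic acid pinacol ester 2 (not isolated)
Conditions: B2pin2 (0.52 equiv), Pd(dppf)Cl2 (3 mol%), KOAc (1.5 equiv), 1,4-dioxane, 90 °C; then degassed aq K3PO4 (3 equiv), 90 °C
Reagents that add atoms: none
Why: One-pot Miyaura borylation–Suzuki–Miyaura homocoupling: with half an equivalent of B2pin2 and the weak base KOAc, zerovalent palladium should turn half of 1 into boronate 2 without coupling, and the aqueous phosphate added afterwards should switch on transmetalation so that 2 couples with the remaining 1 exactly at the brominated carbon ortho to the hydroxyl group, free ortho-bromophenols and ortho-hydroxyarylboronates being tolerated in both reactions.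

Step 2
Reactants: 3 3,3'-dimethoxybiphenyl-2,2'-diol; 4 methyl acrylate (3 equiv)
Product: 5 dimethyl 3,3'-(6,6'-dihydroxy-5,5'-dimethoxybiphenyl-3,3'-diyl)dipropanoate
Conditions: KOtBu (2.05 equiv), DMSO–t-BuOH (5:1), 25 °C, argon; then 4 added over 2 h, 80 °C; AcOH quench
Reagents that add atoms: methyl acrylate (4), C=CC(=O)OC
Why: Double phenoxide C-alkylation by conjugate (Michael) addition: each ring of the dipotassium salt of 3 attacks the β-carbon of 4 through C5, para to the oxygen, to give a 4-substituted cyclohexa-2,5-dienone ester enolate, and tert-butanol relays the proton from the sp3 ring carbon to the enolate, so the arene is restored and a phenoxide is regenerated. The closest known reaction type is the base-catalysed para-alkylation of 2,6-disubstituted phenols with methyl acrylate, as used to make methyl 3-(3,5-di-tert-butyl-4-hydroxyphenyl)propanoate, together with the general carbon selectivity of phenolates toward Michael acceptors under reversible conditions. No ring is closed and no stereocentre is formed. The step needs carbon over oxygen, para over ortho and double over single addition: attack through oxygen gives a β-aryloxy ester that returns to phenoxide and acrylate by E1cB elimination in the basic medium, attack through C1 or C3 gives a dienone that cannot tautomerise because these carbons carry the second ring and the methoxy group and so also reverts, and only the C5 adduct is withdrawn irreversibly by rearomatisation. The two rings are twisted out of conjugation and electronically independent, so the first chain should not slow the second addition, and slow addition of 4 to a medium that holds almost no free alkoxide should keep anionic oligomerisation of the acrylate low.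

Step 3
Reactants: 5 dimethyl 3,3'-(6,6'-dihydroxy-5,5'-dimethoxybiphenyl-3,3'-diyl)dipropanoate
Product: 6 3,3'-(6,6'-dihydroxy-5,5'-dimethoxybiphenyl-3,3'-diyl)dipropanoic acid (target, CNP0122720.0)
Conditions: LiOH·H2O (6 equiv), THF–H2O (3:1), 25 °C, argon; then 1 M HCl to pH 2
Reagents that add atoms: lithium hydroxide, [Li+].[OH-]; water, O
Why: Saponification (acyl substitution by hydroxide) of two unhindered methyl esters; the phenols are carried as phenoxides under argon and are restored on acidification, the aryl methyl ethers are inert, and no stereocentre is involved.

**Compound list**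

1 | 2-bromo-6-methoxyphenol | COc1cccc(Br)c1O | starting material
2 | 2-hydroxy-3-methoxyphenylboronic acid pinacol ester [2-methoxy-6-(4,4,5,5-tetramethyl-1,3,2-dioxaborolan-2-yl)phenol] | COc1cccc(B2OC(C)(C)C(C)(C)O2)c1O | intermediate
3 | 3,3'-dimethoxybiphenyl-2,2'-diol | COc1cccc(-c2cccc(OC)c2O)c1O | intermediate
4 | methyl acrylate | C=CC(=O)OC | starting material
5 | dimethyl 3,3'-(6,6'-dihydroxy-5,5'-dimethoxybiphenyl-3,3'-diyl)dipropanoate | COC(=O)CCc1cc(OC)c(O)c(-c2cc(CCC(=O)OC)cc(OC)c2O)c1 | intermediate
6 | 3,3'-(6,6'-dihydroxy-5,5'-dimethoxybiphenyl-3,3'-diyl)dipropanoic acid (CNP0122720.0) | COc1cc(CCC(=O)O)cc(-c2cc(CCC(=O)O)cc(OC)c2O)c1O | target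

Total step count: 3. Longest linear sequence: 3 steps (1 → 3 → 5 → 6).

**Steps most likely to fail**

Step 2 (key step). Kinetic O-alkylation and base-initiated oligomerisation of the acrylate may outrun the para-C-addition, or the reaction may stop after the first ring. The fallback uses known chemistry and sets out from 3. A two-directional Mannich reaction (aq Me2NH, aq formaldehyde, EtOH, 70 °C), which is para-selective for 2,6-disubstituted phenols, should give 5,5'-bis[(dimethylamino)methyl]-3,3'-dimethoxybiphenyl-2,2'-diol F1. Heating F1 with dimethyl malonate and NaOMe in toluene (amine elimination followed by conjugate addition, as known for phenolic Mannich bases) should give tetramethyl 2,2'-[(6,6'-dihydroxy-5,5'-dimethoxybiphenyl-3,3'-diyl)dimethanediyl]dimalonate F2. Krapcho demethoxycarbonylation (NaCl, wet DMSO, 150 °C) should then return to the route at 5.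

Step 1. Oxidative addition to the electron-rich bromophenoxide may be slow, so that protodeboronation of boronate 2 and hydrodebromination consume the partners before they couple. The fallback sets out from 1. Protection (MOMCl, i-Pr2NEt, CH2Cl2) should give 1-bromo-3-methoxy-2-(methoxymethoxy)benzene F3. Reductive homocoupling with zerovalent nickel generated in the flask (NiCl2(PPh3)2 cat., PPh3, Zn dust, Et4NI, THF, 60 °C) should give 3,3'-dimethoxy-2,2'-bis(methoxymethoxy)biphenyl F4. Acidic methanolysis (HCl, MeOH, 50 °C) should return to the route at 3.

Step 3. The dissolved bis-phenoxide may be oxidised by traces of air during the alkaline hydrolysis, and partly hydrolysed salts may precipitate and stall the reaction. The fallback sets out from 3 and avoids base at the end. The key step is run with benzyl acrylate in place of 4 to give dibenzyl 3,3'-(6,6'-dihydroxy-5,5'-dimethoxybiphenyl-3,3'-diyl)dipropanoate F5. Neutral hydrogenolysis (H2, 1 atm, Pd/C, EtOAc–MeOH, 25 °C) should then release the acid and return to the route at 6.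

**Further compounds**

F1 | step 2 | 5,5'-bis[(dimethylamino)methyl]-3,3'-dimethoxybiphenyl-2,2'-diol | COc1cc(CN(C)C)cc(-c2cc(CN(C)C)cc(OC)c2O)c1O
F2 | step 2 | tetramethyl 2,2'-[(6,6'-dihydroxy-5,5'-dimethoxybiphenyl-3,3'-diyl)dimethanediyl]dimalonate | COc1cc(CC(C(=O)OC)C(=O)OC)cc(-c2cc(CC(C(=O)OC)C(=O)OC)cc(OC)c2O)c1O
F3 | step 1 | 1-bromo-3-methoxy-2-(methoxymethoxy)benzene | COCOc1c(Br)cccc1OC
F4 | step 1 | 3,3'-dimethoxy-2,2'-bis(methoxymethoxy)biphenyl | COCOc1c(OC)cccc1-c1cccc(OC)c1OCOC
F5 | step 3 | dibenzyl 3,3'-(6,6'-dihydroxy-5,5'-dimethoxybiphenyl-3,3'-diyl)dipropanoate | COc1cc(CCC(=O)OCc2ccccc2)cc(-c2cc(CCC(=O)OCc3ccccc3)cc(OC)c2O)c1O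
A1 | direct plan | vanillin (4-hydroxy-3-methoxybenzaldehyde) | COc1cc(C=O)ccc1O
A2 | direct plan | dehydrodivanillin (6,6'-dihydroxy-5,5'-dimethoxybiphenyl-3,3'-dicarbaldehyde) | COc1cc(C=O)cc(-c2cc(C=O)cc(OC)c2O)c1O
A3 | direct plan | malonic acid | OC(=O)CC(=O)O
A4 | direct plan | (E,E)-5,5'-dehydrodiferulic acid | COc1cc(/C=C/C(=O)O)cc(-c2cc(/C=C/C(=O)O)cc(OC)c2O)c1O
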